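## The problem

- The target (19) has two furan-2,5-dione (maleic anhydride) rings. Ring A carries CH2OH on C3 and the linking CH2 on C4. Ring B carries the stereocentre on C3 and the 2-oxohexyl group on C4. The rings are joined, not fused, through A-C4–CH2–C*H(n-pentyl)–B-C3.
- Both ring alkenes are tetrasubstituted and must hold their two carboxyl carbons cis, with four different outer substituents. Stepwise olefination gives E/Z mixtures on such alkenes and would have to be run twice.
- The single (R) stereocentre has no neighbour that could control it. Once ring B exists it is γ to B-C5=O (a vinylogous α-position), so base epimerises it through the dienolate. It must be set absolutely and early, and kept under neutral or acidic conditions afterwards.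
- The CH2 of the 2-oxohexyl group is activated by the ketone and by ring B and enolises easily (alkene migration to the exocyclic position). The ketone should appear late and without base.
- The CH2OH next to ring A can add to an anhydride carbonyl (butenolide acid, oligoesters) and should be freed last. The anhydrides exclude alcohols, amines and hydroxide from the end game.
- The enabling feature: in each ring, C3=C4 with its cis carbonyl carbons C2 and C5 is an internal alkyne plus two CO2. The two C3=C4 units are separated by exactly the sp3 pair C*H–CH2, so the two alkynes form a hepta-1,5-diyne unit and cannot couple with each other. All four carbonyl carbons and both ring oxygens are then non-skeletal, and the skeleton shrinks to a linear C13 chain with one pentyl branch.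

## Retrosynthesis

**19 ⇒ 18 ⇒ 17 (end game, no skeletal bond cut).** The CH2OH is carried as its TIPS ether 18 and the ketone as the secondary carbinol 17. The forward steps are an oxidation and an acidic desilylation, both free of base, so the γ-acidic stereocentre and the activated CH2 are not exposed to enolising conditions.

**17 ⇒ 15 + 4 CO2 (key disconnection).** Cut are the four C–C bonds A-C3–C2, A-C4–C5, B-C3–C2 and B-C4–C5, plus the two anhydride C–O–C bridges. Against building each ring from a maleate piece, this cut removes both tetrasubstituted alkenes, their cis geometry, and every ester hydrolysis. The precursor, diyne 15, is an open chain with two stereocentres and two silyl ethers. The forward reaction must carboxylate both carbons of both triple bonds, cis, without touching the propargylic stereocentre or the propargylic silyl ether.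

**15 ⇒ 14 ⇒ 11 + 12.** Cut is the C(sp)–CH2 bond on the ring-B side. A terminal alkyne and a terminal epoxide give the 2-oxygenated hexyl chain at the right position in one step. An ynone or β,γ-alkynyl ketone would isomerise to an allenone, so the ketone is held as a TES-protected carbinol whose configuration is irrelevant. The forward step needs only acetylide opening of epoxide 12 at its CH2.

**11 ⇒ 10 ⇒ 9 ⇒ 8.** The terminal alkyne carbon is added to aldehyde 10 by one-carbon homologation. The aldehyde comes from the acyl group of imide 8 by reduction and oxidation. This makes the carbonyl carbon of a chiral carboxylic acid derivative into B-C3, so the stereocentre can be set by enolate chemistry.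

**8 ⇒ 6 + 3; 6 ⇒ 4 + 5; 3 ⇒ 2 ⇒ 1.** Cut is the C*–CH2 bond. Alkylating the heptanoyl imide 6 with propargylic bromide 3 brings in the whole ring-A alkyne with its protected hydroxymethyl carbon and sets the (R) centre under auxiliary control. The other two bonds at C* would need an unactivated pentyl halide or an electrophilic alkyne. Bromide 3 comes from 2-butyne-1,4-diol (1) in two steps, and 6 from auxiliary 4 and heptanoyl chloride (5).

## Roads not taken

**Alternative 1: ring-by-ring assembly with maleate chemistry (the obvious route).**
- Cut: C*–CH2 to a preformed ring A, then ring B built from the carboxyl carbon.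
- Forward: alkylation of 6 with the ring-A allylic bromide A1 to give A2; conversion of the acyl group into α-keto ester A3; Horner–Wadsworth–Emmons or aldol–dehydration to the second tetrasubstituted alkene; saponification of four esters.
- Why the chosen plan is better:
  - A1 is ambident (SN2 against SN2').
  - In A3 the stereocentre is α to a ketone and epimerises.
  - The olefination gives E/Z mixtures, of which only one closes to the anhydride.
  - The final hydroxide step meets the γ-acidic stereocentre and the oxohexyl CH2.
  - Each ring costs four or more steps; the chosen plan makes both rings in one step with the geometry fixed by mechanism.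

**Alternative 2: biomimetic union of two intact anhydride monomers.**
- Cut: C*–CH2 only.
- Forward: the γ-(vinylogous) enolate of methyl anhydride A4 attacks the racemic allylic bromide A5.
- Why the chosen plan is better:
  - It would need an enantioconvergent substitution for which the anhydride dienolate offers no handle.
  - The dienolate is α/γ-ambident.
  - A5 has more acidic protons (oxohexyl CH2) than the methyl group of A4.
  - The product stereocentre is γ-acidic under the same basic conditions.
  - It is the shortest route on paper, but the one stereocentre would be uncontrolled.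

**Alternative 3: furans as masked anhydrides.**
- Cut: the same alkyne-to-ring logic, but through bis(3,4-dialkylfuran) A6, for example from diyne 15 by oxazole Diels–Alder/retro-Diels–Alder.
- Forward: twofold singlet-oxygen oxidation, then a further oxidation to the anhydride level.
- Why the chosen plan is better:
  - Unactivated dialkylalkynes need very high temperatures with oxazoles.
  - The two oxidations pass through regio- and stereoisomeric mixtures and need a strong oxidant beside the oxygenated side chain.
  - It takes three operations where CO2 delivers the right oxidation level in one.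

Key step: step 10

Remark 1: the target is taken as the open hydroxymethyl anhydride drawn; its butenolide acid is a ring–chain tautomer, and acidic, non-nucleophilic conditions are assumed to return the drawn form.

Remark 2: the carbinol carbon brought in with epoxide 12 is only a placeholder for the ketone; (R)-12 is used so that 14, 15 and 17 are single stereoisomers, and racemic 12 would serve equally.

## Route

Step 1
Reactants: 1 2-butyne-1,4-diol
Product: 2 4-[(triisopropylsilyl)oxy]but-2-yn-1-ol
Conditions: 1 (3 equiv), TIPSCl (1 equiv), imidazole, DMF, 0 °C to rt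
Reagents that add atoms: triisopropylsilyl chloride (TIPSCl), CC(C)[Si](Cl)(C(C)C)C(C)C
Why: Statistical monosilylation of a symmetric diol; excess water-soluble diol suppresses the bis-ether. TIPS is chosen to survive to the last step and to be a poor leaving group in step 10.

Step 2
Reactants: 2 4-[(triisopropylsilyl)oxy]but-2-yn-1-ol
Product: 3 [(4-bromobut-2-yn-1-yl)oxy]triisopropylsilane
Conditions: CBr4, PPh3, CH2Cl2, 0 °C
Reagents that add atoms: carbon tetrabromide, BrC(Br)(Br)Br
Why: Appel bromination of a primary propargylic alcohol under neutral conditions; the silyl ether is untouched.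

Step 3
Reactants: 4 (S)-4-benzyloxazolidin-2-one; 5 heptanoyl chloride
Product: 6 (S)-4-benzyl-3-heptanoyloxazolidin-2-one
Conditions: Et3N, DMAP (cat.), CH2Cl2, 0 °C to rt
Reagents that add atoms: none
Why: DMAP-catalysed N-acylation of the Evans auxiliary with an acid chloride.

Step 4
Reactants: 6 (S)-4-benzyl-3-heptanoyloxazolidin-2-one; 3 [(4-bromobut-2-yn-1-yl)oxy]triisopropylsilane
Product: 8 (S)-4-benzyl-3-{(2R)-2-[4-(triisopropylsilyloxy)but-2-yn-1-yl]heptanoyl}oxazolidin-2-one, via sodium Z-enolate 7 (not isolated)
Conditions: NaHMDS, THF, −78 °C; then 3, −78 to −40 °C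
Reagents that add atoms: none
Why: Evans asymmetric alkylation: the chelated Z-enolate is attacked by the activated propargylic bromide on the face opposite the benzyl group of the (S)-auxiliary, which should set the (R) configuration of the only stereocentre of the target.

Step 5
Reactants: 8 (S)-4-benzyl-3-{(2R)-2-[4-(triisopropylsilyloxy)but-2-yn-1-yl]heptanoyl}oxazolidin-2-one
Product: 9 (R)-2-[4-(triisopropylsilyloxy)but-2-yn-1-yl]heptan-1-ol
Conditions: LiBH4, MeOH (1 equiv), THF, 0 °C
Reagents that add atoms: none
Why: Reductive cleavage of the N-acyloxazolidinone by LiBH4 gives the primary alcohol without touching the α-centre; auxiliary 4 is recovered.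

Step 6
Reactants: 9 (R)-2-[4-(triisopropylsilyloxy)but-2-yn-1-yl]heptan-1-ol
Product: 10 (R)-2-[4-(triisopropylsilyloxy)but-2-yn-1-yl]heptanal
Conditions: Dess–Martin periodinane, CH2Cl2, 0 °C to rt
Reagents that add atoms: none
Why: Dess–Martin oxidation under non-basic conditions keeps the α-stereocentre; the aldehyde is used directly.

Step 7
Reactants: 10 (R)-2-[4-(triisopropylsilyloxy)but-2-yn-1-yl]heptanal
Product: 11 (R)-triisopropyl[(5-pentylhepta-2,6-diyn-1-yl)oxy]silane
Conditions: dimethyl (1-diazo-2-oxopropyl)phosphonate, K2CO3, MeOH, 0 °C to rt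
Reagents that add atoms: Ohira–Bestmann reagent, dimethyl (1-diazo-2-oxopropyl)phosphonate, CC(=O)C(=[N+]=[N-])P(=O)(OC)OC
Why: Seyferth–Gilbert homologation in the Ohira–Bestmann variant turns the aldehyde into the terminal alkyne in one pot; the diazo carbon becomes the new alkyne CH and the stereocentre becomes propargylic.

Step 8
Reactants: 11 (R)-triisopropyl[(5-pentylhepta-2,6-diyn-1-yl)oxy]silane; 12 (R)-2-butyloxirane
Product: 14 (5R,9R)-9-pentyl-13-[(triisopropylsilyl)oxy]trideca-7,11-diyn-5-ol, via lithium acetylide 13 (not isolated)
Conditions: n-BuLi, THF, −78 °C; BF3·OEt2, then 12, −78 °C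
Reagents that add atoms: none
Why: BF3-promoted opening of a terminal epoxide by a lithium acetylide at the CH2 carbon; the carbinol configuration is carried over unchanged from 12, and only the terminal alkyne C–H is acidic enough for n-BuLi at −78 °C.

Step 9
Reactants: 14 (5R,9R)-9-pentyl-13-[(triisopropylsilyl)oxy]trideca-7,11-diyn-5-ol
Product: 15 triethyl{[(5R,9R)-9-pentyl-13-(triisopropylsilyloxy)trideca-7,11-diyn-5-yl]oxy}silane
Conditions: TESCl, imidazole, CH2Cl2, 0 °C to rt
Reagents that add atoms: chlorotriethylsilane (TESCl), CC[Si](Cl)(CC)CC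
Why: Silylation removes the only protic group before the organometallic step; TES is chosen because the acidic work-up of step 10 cleaves it while the primary TIPS ether stays.

Step 10
Reactants: 15 triethyl{[(5R,9R)-9-pentyl-13-(triisopropylsilyloxy)trideca-7,11-diyn-5-yl]oxy}silane
Product: 17 3-[(2R)-2-hydroxyhexyl]-4-{(2R)-1-[2,5-dioxo-4-({[tri(propan-2-yl)silyl]oxy}methyl)-2,5-dihydrofuran-3-yl]heptan-2-yl}furan-2,5-dione, via dimagnesium tetracarboxylate 16 (not isolated)
Conditions: Ni(acac)2(bpy) (20 mol %), Zn powder (6 equiv), MgBr2 (6 equiv), MS 3 Å, CO2 (1 atm), DMF, rt; then 1 M HCl, THF, rt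
Reagents that add atoms: carbon dioxide, O=C=O
Why: The step relies on the nickel-catalysed reductive double carboxylation of internal alkynes with CO2 (Zn as reductant, MgBr2 as Lewis acid), a known route from dialkylalkynes to maleic anhydrides, run here on both triple bonds of a 1,5-diyne. Ni(0)(bpy) couples the η2-alkyne with CO2 by oxidative cyclisation to an oxanickelacyclopentenone; Mg2+ binds the carboxylate, Zn reduces the alkenylnickel(II) to alkenylnickel(I), a second CO2 inserts into the Ni–C(sp2) bond with retention, and reduction returns Ni(0). Both CO2 units reach the same face of the π bond through the metallacycle, so each alkyne should give only the cis-dicarboxylate, and since both alkyne carbons end up carboxylated the regiochemistry of the first C–C bond does not matter for either unsymmetrical alkyne. On acidification each 2,3-dialkylmaleic acid closes to its anhydride by 5-exo-trig attack of a carboxyl oxygen on the neighbouring carboxyl carbon, and the same aqueous HCl cleaves the secondary TES ether while the primary TIPS ether survives. No stereocentre is created; the propargylic C–H of the (R) centre is not acidic under these reductive, non-basic conditions, carries no leaving group, and becomes γ to an anhydride carbonyl only once the medium is acidic. The step needs full conversion of both alkynes without alkyne–alkyne coupling or β-oxygen elimination: the CH–CH2 spacer allows an intramolecular nickelacyclopentadiene only with a fused cyclobutene, CO2 at saturation with bpy favours carboxylation over oligomerisation, and the bulky silyloxide on the propargylic CH2 is a poor leaving group.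

Step 11
Reactants: 17 3-[(2R)-2-hydroxyhexyl]-4-{(2R)-1-[2,5-dioxo-4-({[tri(propan-2-yl)silyl]oxy}methyl)-2,5-dihydrofuran-3-yl]heptan-2-yl}furan-2,5-dione
Product: 18 3-(2-oxohexyl)-4-{(2R)-1-[2,5-dioxo-4-({[tri(propan-2-yl)silyl]oxy}methyl)-2,5-dihydrofuran-3-yl]heptan-2-yl}furan-2,5-dione
Conditions: Dess–Martin periodinane, CH2Cl2, rt
Reagents that add atoms: none
Why: Dess–Martin oxidation of the secondary carbinol in a weakly acidic, base-free medium that tolerates anhydrides and the TIPS ether; any lactone acid formed by addition of the hydroxyl to ring B is a labile dialkylmaleic half-ester that should return the open alcohol as it is consumed.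

Step 12
Reactants: 18 3-(2-oxohexyl)-4-{(2R)-1-[2,5-dioxo-4-({[tri(propan-2-yl)silyl]oxy}methyl)-2,5-dihydrofuran-3-yl]heptan-2-yl}furan-2,5-dione
Product: 19 3-{(2R)-1-[4-(hydroxymethyl)-2,5-dioxo-2,5-dihydrofuran-3-yl]heptan-2-yl}-4-(2-oxohexyl)furan-2,5-dione
Conditions: 48% aq. HF, MeCN, 0 °C to rt
Reagents that add atoms: none
Why: Acidic fluoride desilylation of the primary TIPS ether; no base is present, so the γ-stereocentre and the activated CH2 are not enolised, and any anhydride opened by water recloses on concentration.

## Compound list

1 | 2-butyne-1,4-diol | OCC#CCO | starting material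
2 | 4-[(triisopropylsilyl)oxy]but-2-yn-1-ol | OCC#CCO[Si](C(C)C)(C(C)C)C(C)C | intermediate
3 | [(4-bromobut-2-yn-1-yl)oxy]triisopropylsilane | BrCC#CCO[Si](C(C)C)(C(C)C)C(C)C | intermediate
4 | (S)-4-benzyloxazolidin-2-one | O=C1N[C@@H](Cc2ccccc2)CO1 | starting material
5 | heptanoyl chloride | CCCCCCC(Cl)=O | starting material
6 | (S)-4-benzyl-3-heptanoyloxazolidin-2-one | CCCCCCC(=O)N1[C@@H](Cc2ccccc2)COC1=O | intermediate
7 | sodium (Z)-enolate of 6 | CCCCC/C=C(\[O-])N1[C@@H](Cc2ccccc2)COC1=O.[Na+] | intermediate (not isolated)
8 | (S)-4-benzyl-3-{(2R)-2-[4-(triisopropylsilyloxy)but-2-yn-1-yl]heptanoyl}oxazolidin-2-one | CCCCC[C@H](CC#CCO[Si](C(C)C)(C(C)C)C(C)C)C(=O)N1[C@@H](Cc2ccccc2)COC1=O | intermediate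
9 | (R)-2-[4-(triisopropylsilyloxy)but-2-yn-1-yl]heptan-1-ol | CCCCC[C@H](CC#CCO[Si](C(C)C)(C(C)C)C(C)C)CO | intermediate
10 | (R)-2-[4-(triisopropylsilyloxy)but-2-yn-1-yl]heptanal | CCCCC[C@H](CC#CCO[Si](C(C)C)(C(C)C)C(C)C)C=O | intermediate
11 | (R)-triisopropyl[(5-pentylhepta-2,6-diyn-1-yl)oxy]silane | CCCCC[C@H](CC#CCO[Si](C(C)C)(C(C)C)C(C)C)C#C | intermediate
12 | (R)-2-butyloxirane, (R)-1,2-epoxyhexane | CCCC[C@@H]1CO1 | starting material
13 | lithium acetylide of 11 | CCCCC[C@H](CC#CCO[Si](C(C)C)(C(C)C)C(C)C)C#C[Li] | intermediate (not isolated)
14 | (5R,9R)-9-pentyl-13-[(triisopropylsilyl)oxy]trideca-7,11-diyn-5-ol | CCCCC[C@H](CC#CCO[Si](C(C)C)(C(C)C)C(C)C)C#CC[C@H](O)CCCC | intermediate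
15 | triethyl{[(5R,9R)-9-pentyl-13-(triisopropylsilyloxy)trideca-7,11-diyn-5-yl]oxy}silane | CCCCC[C@H](CC#CCO[Si](C(C)C)(C(C)C)C(C)C)C#CC[C@H](O[Si](CC)(CC)CC)CCCC | intermediate
16 | dimagnesium tetracarboxylate from 15: each C≡C has become a C(CO2−)=C(CO2−) unit with the carboxylates cis | CCCCC[C@H](C/C(C(=O)[O-])=C(\CO[Si](C(C)C)(C(C)C)C(C)C)C(=O)[O-])/C(C(=O)[O-])=C(\C[C@H](O[Si](CC)(CC)CC)CCCC)C(=O)[O-].[Mg+2].[Mg+2] | intermediate (not isolated)
17 | 3-[(2R)-2-hydroxyhexyl]-4-{(2R)-1-[2,5-dioxo-4-({[tri(propan-2-yl)silyl]oxy}methyl)-2,5-dihydrofuran-3-yl]heptan-2-yl}furan-2,5-dione | CCCCC[C@H](CC1=C(CO[Si](C(C)C)(C(C)C)C(C)C)C(=O)OC1=O)C1=C(C[C@H](O)CCCC)C(=O)OC1=O | intermediate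
18 | 3-(2-oxohexyl)-4-{(2R)-1-[2,5-dioxo-4-({[tri(propan-2-yl)silyl]oxy}methyl)-2,5-dihydrofuran-3-yl]heptan-2-yl}furan-2,5-dione | CCCCC[C@H](CC1=C(CO[Si](C(C)C)(C(C)C)C(C)C)C(=O)OC1=O)C1=C(CC(=O)CCCC)C(=O)OC1=O | intermediate
19 | 3-{(2R)-1-[4-(hydroxymethyl)-2,5-dioxo-2,5-dihydrofuran-3-yl]heptan-2-yl}-4-(2-oxohexyl)furan-2,5-dione | CCCCC[C@H](CC1=C(CO)C(=O)OC1=O)C1=C(CC(=O)CCCC)C(=O)OC1=O | target

## Step count and risks

Total steps: 12. Longest linear sequence: 11 steps (steps 1, 2, 4–12, from 2-butyne-1,4-diol); the branch from 4 and 5 joins at step 4.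

**Step 10 (key step).**
- What may go wrong:
  - The second CO2 insertion may lose to protonation of the alkenyl–metal intermediate by traces of water, which leaves one or both alkynes only hydrocarboxylated.
  - Silyloxide may be eliminated from the alkenyl–metal carbon next to CH2OTIPS, giving an allene.
  - The unsymmetrical dialkylalkynes may turn over slowly, letting Ni(0) oligomerisation compete.
  - MgBr2 may strip the TES group early and create a protic OH.
- Fallback, from 15 back to 17: both alkynes are bis-methoxycarbonylated oxidatively with Pd(II) [Pd(OAc)2 cat., p-benzoquinone, CO (1 atm), MeOH], a syn-alkoxycarbonylpalladation, CO insertion and methanolysis that gives cis-diesters. This affords the tetramethyl bis-maleate F1. Saponification (LiOH, THF/H2O, 0 °C) gives the tetralithium tetracarboxylate F2, and acidification with 1 M HCl closes both rings and cleaves the TES ether to give 17. This uncouples C–C bond formation from ring closure, at the cost of one hydroxide step that must be kept cold and short.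

**Step 11.**
- What may go wrong:
  - The 2-hydroxyhexyl group may sit largely as the five-membered lactone acid formed by addition to ring B and be withheld from the oxidant.
  - The doubly activated CH2 of the product may enolise and react further with the periodinane.
- Fallback, from 14 back to 18: the ketone is installed before the carboxylation and carried as a ketal. Oxidation of 14 with Dess–Martin periodinane gives the β,γ-alkynyl ketone F3. Aprotic ketalisation [1,2-bis(trimethylsilyloxy)ethane, TMSOTf cat., CH2Cl2, −78 °C] gives the dioxolane F4. The conditions of step 10 convert F4 into the dimagnesium tetracarboxylate F5, and the acidic work-up closes both rings and hydrolyses the ketal, giving 18 without a free hydroxy anhydride.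

**Step 7.**
- What may go wrong: partial epimerisation of the α-branched aldehyde 10 by K2CO3/MeOH before homologation would erode the only stereocentre.
- Fallback, from 10 back to 13 and 14: Corey–Fuchs olefination (CBr4, PPh3, CH2Cl2, 0 °C) gives the dibromoalkene F6. n-BuLi (2 equiv, THF, −78 °C) converts F6 by exchange and rearrangement directly into the lithium acetylide 13, which is opened onto 12 as in step 8 to give 14. The aldehyde never meets a base.

**Step 12.**
- What may go wrong:
  - Cleavage of the primary TIPS ether may be slow.
  - During the long reaction the activated CH2 beside the ketone may enolise (alkene migration).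
  - The liberated CH2OH may acylate intermolecularly on concentration.
- Fallback, from 17 back to 19: desilylation is done before the ketone exists (48% aq. HF, MeCN) to give the diol bis-anhydride F7. The secondary carbinol of F7 is then oxidised chemoselectively beside the primary alcohol with NaOCl in acetic acid, an acidic, secondary-selective oxidation, to give 19.

## Further compounds

F1 | step 10 | tetramethyl bis-maleate from 15 (each C≡C converted into C(CO2Me)=C(CO2Me), ester groups cis) | CCCCC[C@H](C/C(C(=O)OC)=C(\CO[Si](C(C)C)(C(C)C)C(C)C)C(=O)OC)/C(C(=O)OC)=C(\C[C@H](O[Si](CC)(CC)CC)CCCC)C(=O)OC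
F2 | step 10 | tetralithium tetracarboxylate from F1 | CCCCC[C@H](C/C(C(=O)[O-])=C(\CO[Si](C(C)C)(C(C)C)C(C)C)C(=O)[O-])/C(C(=O)[O-])=C(\C[C@H](O[Si](CC)(CC)CC)CCCC)C(=O)[O-].[Li+].[Li+].[Li+].[Li+]
F3 | step 11 | (R)-9-pentyl-13-[(triisopropylsilyl)oxy]trideca-7,11-diyn-5-one | CCCCC[C@H](CC#CCO[Si](C(C)C)(C(C)C)C(C)C)C#CCC(=O)CCCC
F4 | step 11 | 2-butyl-2-[(R)-4-pentyl-8-(triisopropylsilyloxy)octa-2,6-diyn-1-yl]-1,3-dioxolane | CCCCC[C@H](CC#CCO[Si](C(C)C)(C(C)C)C(C)C)C#CCC1(CCCC)OCCO1
F5 | step 11 | dimagnesium tetracarboxylate from F4 (carboxylates cis on each alkene) | CCCCC[C@H](C/C(C(=O)[O-])=C(\CO[Si](C(C)C)(C(C)C)C(C)C)C(=O)[O-])/C(C(=O)[O-])=C(\CC1(CCCC)OCCO1)C(=O)[O-].[Mg+2].[Mg+2]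
F6 | step 7 | (R)-{[5-(2,2-dibromoethenyl)dec-2-yn-1-yl]oxy}triisopropylsilane | CCCCC[C@H](CC#CCO[Si](C(C)C)(C(C)C)C(C)C)C=C(Br)Br
F7 | step 12 | 3-[(2R)-2-hydroxyhexyl]-4-{(2R)-1-[4-(hydroxymethyl)-2,5-dioxo-2,5-dihydrofuran-3-yl]heptan-2-yl}furan-2,5-dione | CCCCC[C@H](CC1=C(CO)C(=O)OC1=O)C1=C(C[C@H](O)CCCC)C(=O)OC1=O
A1 | alternative 1 | dimethyl 2-(bromomethyl)-3-{[(triisopropylsilyl)oxy]methyl}maleate (ester groups cis) | COC(=O)/C(CBr)=C(\C(=O)OC)CO[Si](C(C)C)(C(C)C)C(C)C
A2 | alternative 1 | (S)-4-benzyl-3-[(R)-2-({ring-A maleate}methyl)heptanoyl]oxazolidin-2-one, alkylation product of 6 with A1 | CCCCC[C@H](C/C(C(=O)OC)=C(\CO[Si](C(C)C)(C(C)C)C(C)C)C(=O)OC)C(=O)N1[C@@H](Cc2ccccc2)COC1=O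
A3 | alternative 1 | α-keto ester from A2 (methyl 2-oxoalkanoate with the stereocentre α to the ketone) | CCCCC[C@H](C/C(C(=O)OC)=C(\CO[Si](C(C)C)(C(C)C)C(C)C)C(=O)OC)C(=O)C(=O)OC
A4 | alternative 2 | 3-methyl-4-{[(triisopropylsilyl)oxy]methyl}furan-2,5-dione | CC1=C(CO[Si](C(C)C)(C(C)C)C(C)C)C(=O)OC1=O
A5 | alternative 2 | rac-3-(1-bromohexyl)-4-(2-oxohexyl)furan-2,5-dione | CCCCCC(Br)C1=C(CC(=O)CCCC)C(=O)OC1=O
A6 | alternative 3 | bis(3,4-dialkylfuran) corresponding to 15 | CCCCC[C@H](Cc1cocc1CO[Si](C(C)C)(C(C)C)C(C)C)c1cocc1C[C@H](O[Si](CC)(CC)CC)CCCC
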